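The constants of these flasks were hidden, so I read one off the runs myself, with a pencil and no fit.

| setting | elm | cedar | alder | ochre | teal | blue | violet | grey |
|---|---|---|---|---|---|---|---|---|
| first end groups | 0.41 M | 0.20 M | 0.31 M | 0.41 M (fed, over 6.0 h) | 0.41 M | 0.41 M | 0.41 M (fed, over 1.5 h) | 0.41 M |
| second end groups | 1.1 equiv | 1.1 equiv | 1.1 equiv | 1.10 equiv | 1.10 equiv | 1.10 equiv | 1.10 equiv | 1.10 equiv (fed, over 6.0 h) |
| temperature | 20 °C | 35 °C | 20 °C | 35 °C |  | 35 °C | 35 °C |  |
| remark | run made earlier | run made earlier | run made earlier | all else is in the flask from the start; the feed brings no volume worth counting | everything together at the start at 15 °C, warmed to 35 °C at 6.0 h | everything together at the start | all else is in the flask from the start; the feed brings no volume worth counting | the addition at 15 °C, then warmed to 35 °C; the feed brings no volume worth counting |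
| time |  |  |  | 8.0 h | 8.0 h | 8.0 h | 8.0 h | 8.0 h |

| run | time / h | links / % | first end groups / % |
|---|---|---|---|
| elm | 3.00 | 29.2 | 39.4 |
| elm | 6.00 | 36.8 | 19.4 |
| elm | 10.0 | 37.7 | 8.9 |
| elm | 12.0 | 37.3 | 5.9 |
| elm | 15.0 | 38.4 | 4.0 |
| cedar | 0.500 | 14.4 | 43.5 |
| cedar | 1.00 | 18.7 | 21.4 |
| cedar | 2.00 | 18.2 | 5.8 |
| cedar | 3.00 | 17.4 | 2.1 |
| cedar | 6.00 | 18.3 | 0.4 |
| alder | 1.00 | 12.8 | 72.7 |
| alder | 3.00 | 24.4 | 42.2 |
| alder | 6.00 | 29.8 | 21.8 |
| alder | 10.0 | 32.3 | 9.7 |
| alder | 12.0 | 33.2 | 7.0 |

(readings scatter by 0.5 percentage points)

- for links the crystals are counted in
- as a solid, counted per litre of solution: crystals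
- what was read earlier has a scatter of 0.5 percentage points, one standard deviation
- on the list of suspects stand: first end groups + second end groups -> links; crystals <-> links; second end groups -> decomposed reagent; links <-> isomer of the product; first end groups + second end groups -> rings

- the flask that comes out highest in amount of links, in percent of the first end groups charged, or "all alike" when all lie within 1.5 percentage points (ochre / teal / blue / violet / grey / all alike)
- links at the end, in percent of the first end groups charged, ochre
- links at the end, in percent of the first end groups charged, teal
- links at the end, in percent of the first end groups charged, blue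
- links at the end, in percent of the first end groups charged, violet
- links at the end, in percent of the first end groups charged, grey

One thing in elm looked contradictory. Over the first 3.00 h, 48.2% of the first end groups consumed became links, yet from 6.00 h to 15.0 h first end groups fell by 15 percentage points while links rose by 1.6 points, at the same temperature.

I supposed that links need second end groups in their rate and rings do not. The share going to links is then c(second end groups)/(c(second end groups) + c\*). Here c\*, the parity concentration, is the c(second end groups) at which links and rings take equal shares, a selectivity factor in concentration form. I took second end groups as falling one for one with first end groups and used the mean over the first reading.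

elm: mean c(second end groups) = 0.327 M, so c\* = 0.351 M

cedar: share 25.5%, mean 0.164 M, so c\* = 0.478 M

This cleared up elm. At 6.00 h I reckoned c(second end groups) at 0.121 M, below c\*, so the share to links had sunk to 25.6% and was still falling.

Summing the share over the whole consumption, with a and b the charged concentrations of first and second end groups, gave the end state:

Y = 1 − (c\*/a) · ln[(b + c\*)/(b − a + c\*)]

elm: Y = 38.7%, against the late reading of 38.4%

blue: Y = 32.1%

Teal spends its first 6.00 h at 15 °C, cooler than elm at 20 °C, so I gave it elm's Y and expected it to end higher than blue. The share holds no c(first end groups), so Y stood at 32.1% for ochre and violet as well, provided their first end groups were used up and their second end groups went to links and rings and nowhere else. Grey, with its second end groups fed, lay outside Y.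

The forecast said all alike, with 18% for ochre, 19.5% for teal, 19% for blue, 18.7% for violet and 19% for grey, because the flasks would “finish near the same equilibrium”.

The flasks gave 38.6% in teal, 30.8% in blue, 26.5% in violet, 24.0% in grey and 19.2% in ochre, so teal came out highest.

    first end groups + second end groups → links (k = 0.0467 L mol⁻¹ min⁻¹, Ea = 83.0 kJ mol⁻¹)
    crystals ⇌ links, rate k2*(cs2 - [links]) while solid is left; crystals form when [links] > cs2 (solubility = 7.20 mM, k = 0.216 min⁻¹)
    second end groups → decomposed reagent (k = 0.00245 min⁻¹, Ea = 93.0 kJ mol⁻¹)
    links ⇌ isomer of the product (K = 1.55, k = 6.78 × 10⁻⁴ min⁻¹, Ea = 105 kJ mol⁻¹, ΔH = −16.0 kJ mol⁻¹)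
    first end groups + second end groups → rings, rate k5*[first end groups] as long as [second end groups] is above zero (k = 0.0208 min⁻¹, Ea = 101 kJ mol⁻¹)
    (constants at 35 °C)

My c\* of 0.478 M had put blue at 32.1%, 1.3 points above the simulated value, and 0.351 M had put teal at 38.7% against 38.6%. The same 32.1% stood against 19.2% in ochre and 26.5% in violet, which held 0.154 M and 0.0723 M of decomposed reagent at the end, against 0.0397 M in blue. Neither flask was at rest at 8.00 h. Blue had 0% of its first end groups left, but by 80.0 h its isomer of the product had risen from 0.590% to 2.40% and its links had fallen to 29.0%. Teal still held 2.25% of first end groups at 8.00 h; by 80.0 h its rings stood at 61.1% and its links at 36.5%.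

(The runs stem from a simulated flask from invented constants, and the scatter is random.)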